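**Retrosynthetic overview**
- The target comes from its tri-O-methyl bis-quinone by cleavage of the three peri methyl ethers; that bis-quinone comes from an aryl-naphthohydroquinone by oxidative demethylation.
- The hindered aryl–quinone bond is made last, by a 1,2-aryl shift (C4→C3) in a quinol formed by adding a naphthyllithium to the C4 carbonyl of 5,8-dimethoxy-2-methyl-1,4-naphthoquinone.
- The naphthyllithium comes from 8-chloro-1,3,4,5-tetramethoxy-7-methylnaphthalene, made from 8-chloro-7-methyljuglone (m-cresol, chlorination, maleic anhydride annulation), with the 3-OMe introduced by bromination and methanolysis.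
- The quinone partner comes from naphthazarin (hydroquinone plus maleic anhydride) by O-methylation and radical C-methylation.
- Ring order: the quinone ring of each half is annulated onto a purchased benzene ring in two separate melt reactions; no ring is formed after the two halves are joined.

Assumption: the SMILES has no stereodescriptor and no stereocentre, so the hindered aryl–quinone axis is left unassigned and the compound is made as drawn, without control of that axis.

Naming note: the m-cresol-derived half keeps juglone numbering throughout (C1/C4 carbonyl carbons, C5 oxygen peri to C4, C7 methyl, C8 the carbon that carries Cl, Li or the other half).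

**Route**

Step 1
Reactants: 1 3-methylphenol (m-cresol)
Product: 2 4-chloro-3-methylphenol
Conditions: SO2Cl2 (1.05 equiv), Ph2S (cat.), AlCl3 (cat.), neat, 30–50 °C
Reagents that add atoms: sulfuryl chloride, O=S(=O)(Cl)Cl
Why: Electrophilic aromatic chlorination; the hydroxyl directs para and this modified sulfuryl chloride system is the established para-selective chlorination of m-cresol.

Step 2
Reactants: 2 4-chloro-3-methylphenol; 3 maleic anhydride
Product: 4 8-chloro-5-hydroxy-7-methylnaphthalene-1,4-dione (8-chloro-7-methyljuglone)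
Conditions: AlCl3/NaCl melt, 180 °C, 2–5 min; then ice, aq. HCl
Reagents that add atoms: none
Why: Double Friedel–Crafts acylation (melt annulation): acylation ortho to OH, then ring closure ortho to Cl because the para position is blocked; this is the known preparation of this chlorojuglone.

Step 3
Reactants: 4 8-chloro-5-hydroxy-7-methylnaphthalene-1,4-dione
Product: 6 3-bromo-8-chloro-5-hydroxy-7-methylnaphthalene-1,4-dione, via dibromide 5 (not isolated)
Conditions: Br2 (1.05 equiv), AcOH, 20 °C; then NaOAc, 60 °C
Reagents that add atoms: bromine, BrBr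
Why: Bromine addition to the quinone C2=C3 bond, then buffered dehydrobromination through the enol of the hydrogen-bonded C4 carbonyl (loss of H-3 and Br-2), the known addition–elimination route from free juglones to 3-bromojuglones.

Step 4
Reactants: 6 3-bromo-8-chloro-5-hydroxy-7-methylnaphthalene-1,4-dione
Product: 7 8-chloro-5-hydroxy-3-methoxy-7-methylnaphthalene-1,4-dione
Conditions: NaOMe (2.2 equiv), MeOH, 0 → 20 °C; then AcOH
Reagents that add atoms: sodium methoxide, [Na+].[O-]C
Why: Addition–elimination (vinylogous acyl substitution) at C3, the β-carbon of the C1 enone, which stays electrophilic in the phenoxide; the aryl chloride para to the phenoxide is inert.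

Step 5
Reactants: 7 8-chloro-5-hydroxy-3-methoxy-7-methylnaphthalene-1,4-dione
Product: 9 8-chloro-1,3,4,5-tetramethoxy-7-methylnaphthalene, via naphthalenetriol 8 (not isolated)
Conditions: Na2S2O4, Bu4NBr (cat.), THF/H2O, 20 °C; then aq. KOH, Me2SO4, 20 °C, under N2
Reagents that add atoms: dimethyl sulfate, COS(=O)(=O)OC
Why: One-pot reductive methylation (dithionite reduction to the hydroquinone, then phase-transfer Williamson etherification of all three hydroxyls); reducing before adding base protects the methoxyquinone from hydrolysis.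

Step 6
Reactants: 10 hydroquinone (benzene-1,4-diol); 3 maleic anhydride
Product: 11 5,8-dihydroxynaphthalene-1,4-dione (naphthazarin)
Conditions: AlCl3/NaCl melt, 200–220 °C; then aq. HCl, 100 °C
Reagents that add atoms: none
Why: Double Friedel–Crafts acylation of hydroquinone in the melt, the classical naphthazarin synthesis.

Step 7
Reactants: 11 5,8-dihydroxynaphthalene-1,4-dione
Product: 12 5,8-dimethoxynaphthalene-1,4-dione
Conditions: MeI (10 equiv), Ag2O (4 equiv), CHCl3, 40 °C, dark, 48 h
Reagents that add atoms: iodomethane, CI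
Why: Purdie O-methylation with Ag2O/MeI of the chelated peri hydroxyls; the substrate is symmetric, so naphthazarin tautomerism cannot give regioisomers.

Step 8
Reactants: 12 5,8-dimethoxynaphthalene-1,4-dione
Product: 13 5,8-dimethoxy-2-methylnaphthalene-1,4-dione
Conditions: AcOH (5 equiv), AgNO3 (0.3 equiv), (NH4)2S2O8 (1.3 equiv), MeCN/H2O, 65 °C
Reagents that add atoms: acetic acid, CC(=O)O
Why: Jacobsen–Torssell (Kochi-type) decarboxylative radical alkylation: divalent silver formed from AgNO3 and persulfate oxidises acetic acid to a methyl radical, which adds to the quinone C–H position and is re-oxidised; limiting the oxidant keeps it at mono-methylation.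

Step 9
Reactants: 9 8-chloro-1,3,4,5-tetramethoxy-7-methylnaphthalene; 13 5,8-dimethoxy-2-methylnaphthalene-1,4-dione
Product: 16 5,8-dimethoxy-2-methyl-3-(1,3,4,5-tetramethoxy-7-methylnaphthalen-8-yl)naphthalene-1,4-diol, via aryllithium 14 (not isolated), via quinol 15 (not isolated)
Conditions: lithium 4,4'-di-tert-butylbiphenylide (2.05 equiv, pre-formed in THF), THF, −78 °C; then added to 13 (1.2 equiv), THF, −78 °C; then CH2Cl2, CF3CO2H (15 equiv), −78 → 0 °C; aq. Na2S2O4 wash under Ar
Reagents that add atoms: none
Why: Proposed new method: the aryllithium adds 1,2 to the less hindered C4 carbonyl (flanked by C3–H, not by the C2 methyl), and acid then protonates the C1 carbonyl so that C3 becomes electrophilic, the electron-rich aryl group migrates C4→C3 through a phenonium-type bridge with the carbinol oxygen becoming the C4 carbonyl (semipinacol-type 1,2-shift), and tautomerisation to the aromatic hydroquinone makes the shift irreversible; the closest known reaction type is the acid-promoted quinol (dienone–phenol / quinol–enedione) rearrangement of 4-substituted 4-hydroxycyclohexa-2,5-dienones, which has not been shown for a bond with four ortho substituents; the axis forms without stereocontrol.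

Step 10
Reactants: 16 5,8-dimethoxy-2-methyl-3-(1,3,4,5-tetramethoxy-7-methylnaphthalen-8-yl)naphthalene-1,4-diol
Product: 17 8-(5,8-dimethoxy-3-methyl-1,4-dioxo-1,4-dihydronaphthalen-2-yl)-3,5-dimethoxy-7-methylnaphthalene-1,4-dione
Conditions: (NH4)2Ce(NO3)6 (4.5 equiv), MeCN/H2O 2:1, 0 °C, 20 min
Reagents that add atoms: water, O
Why: Oxidative demethylation with tetravalent cerium: the hydroquinone is oxidised to its quinone and the para-dimethoxy pair at C1/C4 of the other half gives the 1,4-quinone with the 3-OMe kept (as 1,2,4-trimethoxyarenes give 2-methoxyquinones); the peri-methoxy rings are deactivated once the quinones are in place.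

Step 11
Reactants: 17 8-(5,8-dimethoxy-3-methyl-1,4-dioxo-1,4-dihydronaphthalen-2-yl)-3,5-dimethoxy-7-methylnaphthalene-1,4-dione
Product: 18 8'-hydroxy-3-methoxy isodiospyrin (target)
Conditions: BCl3 (5 equiv), CH2Cl2, −78 → −10 °C; then H2O
Reagents that add atoms: none
Why: Chelation-controlled Lewis-acid ether cleavage: BCl3 bridges each quinone carbonyl and its peri methoxy oxygen in a six-membered chelate and cleaves those three ethers, while the vinylogous-ester 3-OMe is weakly basic and could only form a five-membered chelate.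

**Compound list**

1 | 3-methylphenol (m-cresol) | Cc1cccc(O)c1 | starting material
2 | 4-chloro-3-methylphenol | Cc1cc(O)ccc1Cl | intermediate
3 | maleic anhydride | O=C1OC(=O)C=C1 | starting material
4 | 8-chloro-5-hydroxy-7-methylnaphthalene-1,4-dione | O=C1C=CC(=O)c2c(O)cc(C)c(Cl)c12 | intermediate
5 | trans-2,3-dibromo-8-chloro-5-hydroxy-7-methyl-2,3-dihydronaphthalene-1,4-dione (racemic, one enantiomer drawn) | O=C1[C@H](Br)[C@@H](Br)C(=O)c2c(O)cc(C)c(Cl)c12 | intermediate (not isolated)
6 | 3-bromo-8-chloro-5-hydroxy-7-methylnaphthalene-1,4-dione | O=C1C=C(Br)C(=O)c2c(O)cc(C)c(Cl)c12 | intermediate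
7 | 8-chloro-5-hydroxy-3-methoxy-7-methylnaphthalene-1,4-dione | COC1=CC(=O)c2c(Cl)c(C)cc(O)c2C1=O | intermediate
8 | 8-chloro-3-methoxy-7-methylnaphthalene-1,4,5-triol | COc1cc(O)c2c(Cl)c(C)cc(O)c2c1O | intermediate (not isolated)
9 | 8-chloro-1,3,4,5-tetramethoxy-7-methylnaphthalene | COc1cc(OC)c2c(Cl)c(C)cc(OC)c2c1OC | intermediate
10 | hydroquinone (benzene-1,4-diol) | Oc1ccc(O)cc1 | starting material
11 | 5,8-dihydroxynaphthalene-1,4-dione (naphthazarin) | O=C1C=CC(=O)c2c(O)ccc(O)c12 | intermediate
12 | 5,8-dimethoxynaphthalene-1,4-dione | COc1ccc(OC)c2c1C(=O)C=CC2=O | intermediate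
13 | 5,8-dimethoxy-2-methylnaphthalene-1,4-dione | COc1ccc(OC)c2c1C(=O)C(C)=CC2=O | intermediate
14 | (1,3,4,5-tetramethoxy-7-methylnaphthalen-8-yl)lithium | [Li]c1c(C)cc(OC)c2c(OC)c(OC)cc(OC)c12 | intermediate (not isolated)
15 | 4-hydroxy-5,8-dimethoxy-2-methyl-4-(1,3,4,5-tetramethoxy-7-methylnaphthalen-8-yl)naphthalen-1(4H)-one (racemic at C4; formed as its lithium alkoxide, protonated in the flask) | COc1ccc(OC)c2c1C(=O)C(C)=CC2(O)c1c(C)cc(OC)c2c(OC)c(OC)cc(OC)c12 | intermediate (not isolated)
16 | 5,8-dimethoxy-2-methyl-3-(1,3,4,5-tetramethoxy-7-methylnaphthalen-8-yl)naphthalene-1,4-diol (axis unassigned) | COc1ccc(OC)c2c(O)c(-c3c(C)cc(OC)c4c(OC)c(OC)cc(OC)c34)c(C)c(O)c12 | intermediate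
17 | 8-(5,8-dimethoxy-3-methyl-1,4-dioxo-1,4-dihydronaphthalen-2-yl)-3,5-dimethoxy-7-methylnaphthalene-1,4-dione (axis unassigned) | COC1=CC(=O)c2c(C3=C(C)C(=O)c4c(OC)ccc(OC)c4C3=O)c(C)cc(OC)c2C1=O | intermediate
18 | 8'-hydroxy-3-methoxy isodiospyrin (axis unassigned, as in the given SMILES) | COC1=CC(=O)c2c(C3=C(C)C(=O)c4c(O)ccc(O)c4C3=O)c(C)cc(O)c2C1=O | target

**Count and risks**

Total steps: 11. Longest linear sequence: 8 (steps 1, 2, 3, 4, 5, 9, 10, 11); the quinone partner takes 3 steps (6, 7, 8).

Steps most likely to fail: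

1. Step 9 (the new addition/1,2-aryl shift). The hindered, electron-rich aryllithium may transfer an electron to the quinone or deprotonate its C2 methyl instead of adding. In acid the quinol may lose the aryl group (retro-addition) instead of rearranging. Fallback by known chemistry, setting out from 9 and 13: Miyaura borylation of 9 (B2pin2, Pd2(dba)3, XPhos, KOAc, dioxane, 100 °C) gives 2-(1,3,4,5-tetramethoxy-7-methylnaphthalen-8-yl)-4,4,5,5-tetramethyl-1,3,2-dioxaborolane F1. Bromine in AcOH converts 13 into trans-2,3-dibromo-5,8-dimethoxy-2-methyl-2,3-dihydronaphthalene-1,4-dione F2, which with NaOAc loses HBr to give 2-bromo-5,8-dimethoxy-3-methylnaphthalene-1,4-dione F3. Suzuki–Miyaura coupling of F1 with F3 (Pd(OAc)2, SPhos, K3PO4, toluene/H2O, 100 °C) gives 5,8-dimethoxy-2-methyl-3-(1,3,4,5-tetramethoxy-7-methylnaphthalen-8-yl)naphthalene-1,4-dione F4. Oxidation of F4 with (NH4)2Ce(NO3)6 under the conditions of step 10 comes back to the route at 17.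

2. Step 11 (selective cleavage of three peri methyl ethers beside the quinone 3-OMe). BCl3 may also cleave the vinylogous-ester methoxy group. Fallback, setting out from 17: exhaustive demethylation with BBr3 (excess, CH2Cl2, −78 → 20 °C) gives 3,5-dihydroxy-8-(5,8-dihydroxy-3-methyl-1,4-dioxo-1,4-dihydronaphthalen-2-yl)-7-methylnaphthalene-1,4-dione F5. Its hydroxyquinone (vinylogous acid) OH alone is then re-etherified with MeOH and catalytic HCl at 65 °C, as for lawsone; the hydrogen-bonded peri phenols do not react. This comes back to the route at 18.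

3. Step 7 (direct O-methylation of the chelated naphthazarin hydroxyls). The reaction may stall at the monomethyl ether or give a low yield. Fallback, setting out from 11: reductive methylation (Na2S2O4, then aq. KOH/Me2SO4, as in step 5) passes through naphthalene-1,4,5,8-tetrol F6 and gives 1,4,5,8-tetramethoxynaphthalene F7. Oxidative demethylation of one ring of F7 with (NH4)2Ce(NO3)6 (MeCN/H2O, 0 °C) comes back to the route at 12; the symmetry of F7 makes the regiochemistry unambiguous.

**Further compounds**

F1 | step 9 | 2-(1,3,4,5-tetramethoxy-7-methylnaphthalen-8-yl)-4,4,5,5-tetramethyl-1,3,2-dioxaborolane | Cc1cc(OC)c2c(OC)c(OC)cc(OC)c2c1B1OC(C)(C)C(C)(C)O1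
F2 | step 9 | trans-2,3-dibromo-5,8-dimethoxy-2-methyl-2,3-dihydronaphthalene-1,4-dione (racemic, one enantiomer drawn) | COc1ccc(OC)c2c1C(=O)[C@](C)(Br)[C@@H](Br)C2=O
F3 | step 9 | 2-bromo-5,8-dimethoxy-3-methylnaphthalene-1,4-dione | COc1ccc(OC)c2c1C(=O)C(C)=C(Br)C2=O
F4 | step 9 | 5,8-dimethoxy-2-methyl-3-(1,3,4,5-tetramethoxy-7-methylnaphthalen-8-yl)naphthalene-1,4-dione | COc1ccc(OC)c2c1C(=O)C(C)=C(C2=O)c1c(C)cc(OC)c2c(OC)c(OC)cc(OC)c12
F5 | step 11 | 3,5-dihydroxy-8-(5,8-dihydroxy-3-methyl-1,4-dioxo-1,4-dihydronaphthalen-2-yl)-7-methylnaphthalene-1,4-dione | OC1=CC(=O)c2c(C3=C(C)C(=O)c4c(O)ccc(O)c4C3=O)c(C)cc(O)c2C1=O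
F6 | step 7 | naphthalene-1,4,5,8-tetrol | Oc1ccc(O)c2c(O)ccc(O)c12
F7 | step 7 | 1,4,5,8-tetramethoxynaphthalene | COc1ccc(OC)c2c(OC)ccc(OC)c12
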